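Slowest in this flask is the coupling step, the rate-limiting step, with a time of 11.6 s at the full charge of starting material against half-lives of 0.23 s and 2.20 s for the two steps out of the intermediate.

    intermediate ⇌ target (K1 = 0.64, k1 = 3.0 s⁻¹)
    intermediate ⇌ isomer of the product (K2 = 2.7, k2 = 0.23 s⁻¹)
    crystals ⇌ target, rate k3*(cs3 - [target]) while solid is left; crystals form when [target] > cs3 (cs3 = 16 mM, k3 = 4.6 s⁻¹)
    starting material + coupling partner → intermediate + released group (k4 = 0.24 L mol⁻¹ s⁻¹)

starting material 0.36 M; coupling partner 0.360 M (in portions, 4); time 50 s; the portions of coupling partner follow each other after 12 s, the first at the start

- the state of affairs at 50 s: stopped, and by what, or still going (forward and back rates have come level / it is still moving / the coupling partner has run out first / all of the starting material has reacted)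
- the target standing at 50 s, as a percentage of the starting material charged
- the isomer of the product standing at 50 s, as a percentage of the starting material charged
- the intermediate standing at 50 s, as a percentage of the starting material charged

- target is meant together with its crystals
- solid, in amounts per volume of the solution: crystals
- the reaction counts as stopped when no species that holds the starting material changes by six tenths of a point or more over the second half of the time
- run time (flask): 50 s

Minutes of the meeting. The chair argued that step 1 keeps up with the coupling step, because its half-life of 0.23 s is short against the 50 s of the run. The chair added that crystals, once present, keep dissolved target close to 16 mM, because their exchange time of 0.217 s is short against the coupling time.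

From this the chair took 6.94%: the held share, the fraction of the charge standing as intermediate when dissolved target sits at its solubility. It is the solubility divided by K1 and by the charge of starting material. While crystals grow, dissolved target stands above solubility, so the held share is a floor.

The isomer relaxes with a half-life of 2.20 s, short against the run, so the chair expected it near K2 times the held share, 18.8%. Solid needs a conversion of about 30.1% once the isomer has caught up, less than the charge of coupling partner allows. The chair's own reckoning stopped there and gave no number for the target.

The member who made the forecast reported: it is still moving, with target 42% (39% to 45%), isomer 20% (18% to 22%) and intermediate 7.5% (7% to 8%). The stated ground was “Crystals pin dissolved target”. The chair noted that the forecast's intermediate stands 0.56 percentage points above the floor.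

At 50 s in this flask, it is still moving, with target 42.0%, isomer 20.1% and intermediate 7.50%. Of that target, 37.3% of the charge stands as crystals, so solid is present at the reading. The intermediate reads 0.56 points above the held share. In the neighbour charged with 1.4 M of starting material, which holds 17.1% as crystals at 50.0 s, the held share becomes 1.79%, and that neighbour's intermediate stands at 1.85%.

Its constants were set for the occasion; the rest is arithmetic.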